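Numbering: ten-membered ring C1–C10 (C1=C10 with methyl C14 on C10, tiglate on C2, C4=C5 with C15H2OAc on C4, lactone O on C6, OH on C8); lactone C12(=O)–C11(=C13H2), C11 on C7. Enabling feature: C7 is the β-carbon of the lactone carbonyl C12 and neighbours the carbinol carbon C8, so a C8 ketyl can add to C7 of a C7=C11 butenolide and close the ten-membered ring onto the finished five-membered lactone.
Cuts, in retrosynthetic order: the C15 acetate and C2 tiglate C–O bonds and C11=C13; C7–C8 (ten-membered ring); the lactone C12–O bond and C6–C7; C8–C9 and C1–C10; C3–C4.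
Forward: C3–C4 (alkenyllithium + glycidyl ether), C1–C10 (Grignard), C8–C9 (Wittig–Still shift), C6–C7 (alkynylation); the butenolide ring forms first (semihydrogenation–lactonisation), the ten-membered ring second (SmI2, step 19); then methylene, tiglate, acetate.
Stereochemistry: C2 from (R)-glycidol; C6 from the catalyst-controlled alkynylation; C7 and C8 from the ring closure (addition anti to the C6 substituent, samarium chelate); C4=C5 geometry from syn-hydrostannation, C1=C10 geometry from the [2,3]-shift.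

Key step: step 19

Abbreviations: TES = triethylsilyl, TBS = tert-butyldimethylsilyl, TBDPS = tert-butyldiphenylsilyl, PMB = 4-methoxybenzyl, DMP = Dess–Martin periodinane.
Assumption: (S,S)-ProPhenol is taken to deliver the alkynyl group to the enal face that gives the 4R alcohol 23; if a model enal shows the opposite sense, the (R,R)-ligand is used in the same step.

Step 1
Reactants: 1 but-2-yne-1,4-diol
Product: 2 (E)-2-(tributylstannyl)but-2-ene-1,4-diol
Conditions: Bu3SnH, PdCl2(PPh3)2 (cat.), THF, rt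
Reagents that add atoms: tributyltin hydride, CCCC[SnH](CCCC)CCCC
Why: Palladium-catalysed hydrostannation adds H and SnBu3 syn across the symmetrical alkyne, so the two CH2OH groups (future C15 and C6) end up cis on the future C4=C5 alkene with tin on C4 and no regiochemical issue.

Step 2
Reactants: 2 (E)-2-(tributylstannyl)but-2-ene-1,4-diol
Product: 3 (E)-2-(tributylstannyl)-4-(triethylsilyloxy)but-2-en-1-ol
Conditions: TESCl (1.0 equiv), imidazole, CH2Cl2, −78 to −40 °C
Reagents that add atoms: chlorotriethylsilane, CC[Si](Cl)(CC)CC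
Why: Sterically controlled monosilylation: the hydroxyl on the carbon next to the bulky Bu3Sn group (C15–OH) is shielded, so one equivalent of TESCl at low temperature should take the distal C6–OH.

Step 3
Reactants: 3 mono-TES stannyl alcohol
Product: 4 (E)-1-(tert-butyldiphenylsilyloxy)-2-(tributylstannyl)-4-(triethylsilyloxy)but-2-ene
Conditions: TBDPSCl, imidazole, DMF, rt
Reagents that add atoms: tert-butylchlorodiphenylsilane, CC(C)(C)[Si](Cl)(c1ccccc1)c1ccccc1
Why: Routine silyl ether formation puts the robust TBDPS group on C15–OH, where it is meant to stay until step 25.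

Step 4
Reactants: 5 (R)-glycidol
Product: 6 (S)-2-{[(4-methoxybenzyl)oxy]methyl}oxirane
Conditions: NaH, PMBCl, Bu4NI (cat.), THF/DMF, 0 °C
Reagents that add atoms: 4-methoxybenzyl chloride, COc1ccc(CCl)cc1
Why: Williamson etherification of the primary hydroxyl leaves the epoxide stereocentre untouched (the descriptor changes from R to S only through the priority rules).

Step 5
Reactants: 4 bis-silylated alkenylstannane; 6 (S)-PMB glycidyl ether
Product: 8 (2S,4Z)-4-[(tert-butyldiphenylsilyloxy)methyl]-1-[(4-methoxybenzyl)oxy]-6-(triethylsilyloxy)hex-4-en-2-ol, via alkenyllithium 7 (not isolated)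
Conditions: n-BuLi, THF, −78 °C; then 6, BF3·OEt2, −78 °C
Reagents that add atoms: none
Why: Tin–lithium exchange proceeds with retention of alkene geometry and the alkenyllithium opens the BF3-activated epoxide at its CH2 terminus (SN2 epoxide opening), forming C3–C4 and leaving the C2 configuration from glycidol intact.

Step 6
Reactants: 8 secondary alcohol
Product: 9 (4S)-4-{(2Z)-2-[(tert-butyldiphenylsilyloxy)methyl]-4-(triethylsilyloxy)but-2-en-1-yl}-2-(4-methoxyphenyl)-1,3-dioxolane (both epimers at the acetal carbon)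
Conditions: DDQ, 4 Å molecular sieves, CH2Cl2, 0 °C
Reagents that add atoms: none
Why: DDQ oxidises the PMB ether to the benzylic oxocarbenium ion, which the neighbouring C2 hydroxyl traps under anhydrous conditions to give the p-methoxybenzylidene acetal (oxidative acetalisation) without touching C2.

Step 7
Reactants: 9 p-methoxybenzylidene acetal
Product: 10 (2S,4Z)-4-[(tert-butyldiphenylsilyloxy)methyl]-2-[(4-methoxybenzyl)oxy]-6-(triethylsilyloxy)hex-4-en-1-ol
Conditions: i-Bu2AlH, CH2Cl2, −78 to 0 °C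
Reagents that add atoms: none
Why: Regioselective reductive acetal opening: i-Bu2AlH coordinates the less hindered primary oxygen and delivers hydride to the acetal carbon, so PMB stays on the secondary C2 oxygen and C1–OH is freed.

Step 8
Reactants: 10 primary alcohol
Product: 11 (2S,4Z)-4-[(tert-butyldiphenylsilyloxy)methyl]-2-[(4-methoxybenzyl)oxy]-6-(triethylsilyloxy)hex-4-enal
Conditions: DMP, NaHCO3, CH2Cl2, 0 °C to rt
Reagents that add atoms: none
Why: Buffered Dess–Martin oxidation gives the α-alkoxy aldehyde under non-basic conditions that should not epimerise C2.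

Step 9
Reactants: 11 α-alkoxy aldehyde; 12 isopropenylmagnesium bromide
Product: 13 (4S,6Z)-6-[(tert-butyldiphenylsilyloxy)methyl]-4-[(4-methoxybenzyl)oxy]-2-methyl-8-(triethylsilyloxy)octa-1,6-dien-3-ol (both C3 epimers)
Conditions: THF, −78 °C
Reagents that add atoms: none
Why: Grignard addition to the aldehyde forms C1–C10; the configuration of the new C1 carbinol is irrelevant because C1 becomes an alkene carbon in step 11.

Step 10
Reactants: 13 methallylic alcohol; 14 tributyl(iodomethyl)stannane
Product: 16 tributylstannylmethyl ether of 13, via potassium alkoxide 15 (not isolated)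
Conditions: KH, THF, 0 °C; then 14, 0 °C to rt
Reagents that add atoms: none
Why: Williamson etherification of the potassium alkoxide with the primary iodide installs the stannylmethyl ether needed for the [2,3]-shift.

Step 11
Reactants: 16 stannylmethyl ether
Product: 18 (3Z,5S,7Z)-7-[(tert-butyldiphenylsilyloxy)methyl]-5-[(4-methoxybenzyl)oxy]-3-methyl-9-(triethylsilyloxy)nona-3,7-dien-1-ol, via lithiomethyl ether 17 (not isolated)
Conditions: n-BuLi, THF, −78 °C
Reagents that add atoms: none
Why: Tin–lithium exchange gives the α-alkoxymethyllithium, which undergoes the Wittig–Still [2,3]-sigmatropic rearrangement, forming C8–C9; in the envelope transition state the C2 substituent on the carbinol carbon sits pseudo-axial to avoid the vinylic methyl group, which should give the Z-configured C1=C10 alkene.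

Step 12
Reactants: 18 homoallylic alcohol
Product: 19 C8 TBS ether of 18
Conditions: TBSCl, imidazole, CH2Cl2, rt
Reagents that add atoms: tert-butylchlorodimethylsilane, CC(C)(C)[Si](C)(C)Cl
Why: Routine silylation of the primary C8 hydroxyl.

Step 13
Reactants: 19 tris-silyl ether
Product: 20 (2Z,5S,6Z)-9-(tert-butyldimethylsilyloxy)-3-[(tert-butyldiphenylsilyloxy)methyl]-5-[(4-methoxybenzyl)oxy]-7-methylnona-2,6-dien-1-ol
Conditions: PPTS (cat.), MeOH/CH2Cl2, 0 °C
Reagents that add atoms: none
Why: Acid-catalysed methanolysis removes a primary TES ether far faster than primary TBS or TBDPS ethers (selective desilylation).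

Step 14
Reactants: 20 allylic alcohol
Product: 21 (2Z,5S,6Z)-9-(tert-butyldimethylsilyloxy)-3-[(tert-butyldiphenylsilyloxy)methyl]-5-[(4-methoxybenzyl)oxy]-7-methylnona-2,6-dienal
Conditions: MnO2, CH2Cl2, rt
Reagents that add atoms: none
Why: MnO2 oxidises allylic alcohols selectively and under neutral conditions, so the Z-enal should form without isomerisation (the cis C15 oxygen is silylated and cannot form a lactol).

Step 15
Reactants: 21 Z-enal; 22 methyl propiolate
Product: 23 methyl (4R,5Z,8S,9Z)-12-(tert-butyldimethylsilyloxy)-6-[(tert-butyldiphenylsilyloxy)methyl]-4-hydroxy-8-[(4-methoxybenzyl)oxy]-10-methyldodeca-5,9-dien-2-ynoate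
Conditions: Me2Zn, (S,S)-ProPhenol (20 mol %), Ph3PO (40 mol %), toluene, 0–4 °C
Reagents that add atoms: none
Why: Zinc–ProPhenol-catalysed enantioselective alkynylation of an α,β-unsaturated aldehyde: the dinuclear zinc catalyst binds the enal and the zinc alkynylide and should deliver the alkynyl group to one face, forming C6–C7 and setting C6 (4R in 23) under catalyst control.

Step 16
Reactants: 23 γ-hydroxy ynoate
Product: 25 (5S)-5-{(1Z,4S,5Z)-8-(tert-butyldimethylsilyloxy)-2-[(tert-butyldiphenylsilyloxy)methyl]-4-[(4-methoxybenzyl)oxy]-6-methylocta-1,5-dien-1-yl}furan-2(5H)-one, via Z-hydroxy enoate 24 (not isolated)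
Conditions: H2 (1 atm), Pd/CaCO3 poisoned with Pb(OAc)2, quinoline, EtOAc, rt; then PPTS (cat.), CH2Cl2, rt
Reagents that add atoms: none
Why: Lindlar semihydrogenation gives the Z-configured γ-hydroxy enoate, in which the C6 hydroxyl lies next to the ester and lactonises under mild acid to the butenolide; trisubstituted alkenes and the PMB ether should not be reduced and C6 is untouched.

Step 17
Reactants: 25 butenolide
Product: 26 C8 alcohol (25 without the TBS group)
Conditions: CSA (cat.), MeOH/CH2Cl2, 0 °C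
Reagents that add atoms: none
Why: Acid-catalysed methanolysis cleaves the primary TBS ether while the primary TBDPS ether, which is far more stable to acid, should survive (selective desilylation).

Step 18
Reactants: 26 hydroxy butenolide
Product: 27 (3Z,5S,7Z)-7-[(tert-butyldiphenylsilyloxy)methyl]-5-[(4-methoxybenzyl)oxy]-3-methyl-8-[(2S)-5-oxo-2,5-dihydrofuran-2-yl]octa-3,7-dienal
Conditions: DMP, NaHCO3, CH2Cl2, 0 °C
Reagents that add atoms: none
Why: Buffered Dess–Martin oxidation gives the β,γ-unsaturated aldehyde under neutral conditions that should neither move C1=C10 into conjugation nor epimerise the doubly allylic C6; the aldehyde is used at once.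

Step 19
Reactants: 27 open-chain C8 aldehyde with the C6 butenolide
Product: 29 (2S,6R,7R,8R)-15-(tert-butyldiphenylsilyloxy)-8-hydroxy-2-[(4-methoxybenzyl)oxy]germacra-1(10),4-dien-12,6-olide (both ring alkenes Z by the priority rules; trans-fused lactone), via trivalent samarium enolate 28 (not isolated)
Conditions: SmI2 (3 equiv), t-BuOH (3 equiv), THF, −78 °C, 27 added over 6 h by syringe pump (final 2 mM), then to −20 °C; no HMPA
Reagents that add atoms: none
Why: Proposed new method: SmI2 reduces the C8 aldehyde to a samarium ketyl, the ketyl carbon adds to C7 (the β-carbon of the butenolide, C7=C11), a second SmI2 reduces the C11 radical to the samarium enolate 28 and t-BuOH protonates C11, so that C7–C8, the C8 hydroxyl and the saturated lactone form in one operation. The closest known reaction type is the SmI2 ketyl–olefin cyclisation of aldehydes onto α,β-unsaturated esters and lactones, which is established for five- to eight-membered rings; the ten-membered closure is the extension proposed here. The ring closes in the 10-exo-trig mode with respect to C7=C11, and closure should be helped by the two trisubstituted alkenes and the flat butenolide, which leave only C2, C3 and C9 as sp3 ring atoms in the tether, by slow addition at high dilution, which suppresses pinacol coupling, and by the persistence of ketyl radicals in the absence of HMPA. C7 is set by addition to the butenolide face anti to the C5 substituent on C6, which gives the trans-fused lactone, and C8 by a transition state in which trivalent samarium bridges the ketyl oxygen and the lactone carbonyl oxygen. The step needs the aldehyde to be reduced in preference to the butenolide (whose reduction would expel the C6 carboxylate) and the ketyl to choose C7: SmI2 without HMPA should reduce only the aldehyde, the butenolide is the only electron-poor alkene, and C1=C10 and C4=C5 are unactivated and trisubstituted.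

Step 20
Reactants: 29 macrocyclic hydroxy lactone
Product: 30 C8 TBS ether of 29
Conditions: TBSOTf, 2,6-lutidine, CH2Cl2, −78 to 0 °C
Reagents that add atoms: tert-butyldimethylsilyl triflate, CC(C)(C)[Si](C)(C)OS(=O)(=O)C(F)(F)F
Why: Silylation with the silyl triflate protects the hindered secondary C8 hydroxyl and removes the risk that its alkoxide attacks C12 (translactonisation) in step 21.

Step 21
Reactants: 30 silylated lactone; 31 N,N-dimethylmethyleneiminium iodide (Eschenmoser's salt)
Product: 33 11-(dimethylaminomethyl) lactone (C11 configuration not controlled), via lithium enolate 32 (not isolated)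
Conditions: LiN(i-Pr)2, THF, −78 °C; then 31, −78 °C to rt
Reagents that add atoms: none
Why: Deprotonation at C11 gives the lactone enolate, which is aminomethylated by the iminium salt (Mannich reaction); the C11 configuration is irrelevant and C7 is not enolisable.

Step 22
Reactants: 33 Mannich base
Product: 35 11(13)-methylene lactone (C8–OTBS, C2–OPMB, C15–OTBDPS), via trimethylammonium iodide 34 (not isolated)
Conditions: MeI, MeOH, rt; then NaHCO3 (aq.), CH2Cl2, rt
Reagents that add atoms: none
Why: N-Methylation makes trimethylamine a leaving group and mild base then eliminates it (Hofmann-type E1cB elimination) to give the exocyclic C11=C13 alkene.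

Step 23
Reactants: 35 α-methylene lactone
Product: 36 C2 alcohol (35 without the PMB group)
Conditions: DDQ, CH2Cl2/pH 7 buffer, 0 °C
Reagents that add atoms: none
Why: Oxidative cleavage of the PMB ether by DDQ in wet solvent frees the C2 hydroxyl; silyl ethers and the electron-poor methylene lactone should be inert.

Step 24
Reactants: 36 C2 alcohol; 37 tigloyl chloride [(E)-2-methylbut-2-enoyl chloride]
Product: 38 C2 tiglate of 36
Conditions: DMAP (cat.), pyridine, CH2Cl2, 0 °C to rt
Reagents that add atoms: none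
Why: DMAP-catalysed acylation of the secondary allylic alcohol with the E-configured acid chloride; the weak base pyridine avoids ketene formation, so the E geometry of the tiglate should be kept.

Step 25
Reactants: 38 bis-silylated tiglate
Product: 39 C8,C15-diol (2-O-tigloyl, 11(13)-methylene lactone)
Conditions: HF·pyridine, pyridine, THF, 0 °C to rt
Reagents that add atoms: none
Why: Fluoride-mediated desilylation with buffered HF·pyridine cleaves both the TBDPS and the TBS ether under slightly acidic conditions, which avoids a free C8 alkoxide that could attack C12.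

Step 26
Reactants: 39 diol
Product: 40 target, (2S,6R,7R,8R)-15-acetoxy-8-hydroxy-2-(tigloyloxy)germacra-1(10),4,11(13)-trien-12,6-olide
Conditions: AcCl (1.05 equiv), 2,4,6-collidine, CH2Cl2, −78 °C
Reagents that add atoms: acetyl chloride, CC(=O)Cl
Why: Chemoselective acylation: with AcCl and collidine at low temperature the primary allylic C15 hydroxyl should react much faster than the hindered secondary C8 hydroxyl.

Compound list
1 | but-2-yne-1,4-diol | OCC#CCO | starting material
2 | (E)-2-(tributylstannyl)but-2-ene-1,4-diol | OC/C=C(\CO)[Sn](CCCC)(CCCC)CCCC | intermediate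
3 | (E)-2-(tributylstannyl)-4-(triethylsilyloxy)but-2-en-1-ol | CC[Si](CC)(CC)OC/C=C(\CO)[Sn](CCCC)(CCCC)CCCC | intermediate
4 | (E)-1-(tert-butyldiphenylsilyloxy)-2-(tributylstannyl)-4-(triethylsilyloxy)but-2-ene | CC[Si](CC)(CC)OC/C=C(\CO[Si](c1ccccc1)(c1ccccc1)C(C)(C)C)[Sn](CCCC)(CCCC)CCCC | intermediate
5 | (R)-glycidol | OC[C@@H]1CO1 | starting material
6 | (S)-2-{[(4-methoxybenzyl)oxy]methyl}oxirane | COc1ccc(COC[C@@H]2CO2)cc1 | intermediate
7 | (Z)-[1-(tert-butyldiphenylsilyloxy)-4-(triethylsilyloxy)but-2-en-2-yl]lithium (not isolated) | CC[Si](CC)(CC)OC/C=C(\CO[Si](c1ccccc1)(c1ccccc1)C(C)(C)C)[Li] | intermediate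
8 | (2S,4Z)-4-[(tert-butyldiphenylsilyloxy)methyl]-1-[(4-methoxybenzyl)oxy]-6-(triethylsilyloxy)hex-4-en-2-ol | COc1ccc(COC[C@@H](O)C/C(CO[Si](c2ccccc2)(c2ccccc2)C(C)(C)C)=C/CO[Si](CC)(CC)CC)cc1 | intermediate
9 | (4S)-4-{(2Z)-2-[(tert-butyldiphenylsilyloxy)methyl]-4-(triethylsilyloxy)but-2-en-1-yl}-2-(4-methoxyphenyl)-1,3-dioxolane (acetal epimers) | COc1ccc(C2OC[C@H](C/C(CO[Si](c3ccccc3)(c3ccccc3)C(C)(C)C)=C/CO[Si](CC)(CC)CC)O2)cc1 | intermediate
10 | (2S,4Z)-4-[(tert-butyldiphenylsilyloxy)methyl]-2-[(4-methoxybenzyl)oxy]-6-(triethylsilyloxy)hex-4-en-1-ol | COc1ccc(CO[C@H](CO)C/C(CO[Si](c2ccccc2)(c2ccccc2)C(C)(C)C)=C/CO[Si](CC)(CC)CC)cc1 | intermediate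
11 | (2S,4Z)-4-[(tert-butyldiphenylsilyloxy)methyl]-2-[(4-methoxybenzyl)oxy]-6-(triethylsilyloxy)hex-4-enal | COc1ccc(CO[C@H](C=O)C/C(CO[Si](c2ccccc2)(c2ccccc2)C(C)(C)C)=C/CO[Si](CC)(CC)CC)cc1 | intermediate
12 | isopropenylmagnesium bromide | CC(=C)[Mg]Br | starting material
13 | (4S,6Z)-6-[(tert-butyldiphenylsilyloxy)methyl]-4-[(4-methoxybenzyl)oxy]-2-methyl-8-(triethylsilyloxy)octa-1,6-dien-3-ol (C3 epimers) | COc1ccc(CO[C@H](C(O)C(C)=C)C/C(CO[Si](c2ccccc2)(c2ccccc2)C(C)(C)C)=C/CO[Si](CC)(CC)CC)cc1 | intermediate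
14 | tributyl(iodomethyl)stannane | CCCC[Sn](CCCC)(CCCC)CI | starting material
15 | potassium alkoxide of 13 (not isolated) | COc1ccc(CO[C@H](C(O[K])C(C)=C)C/C(CO[Si](c2ccccc2)(c2ccccc2)C(C)(C)C)=C/CO[Si](CC)(CC)CC)cc1 | intermediate
16 | tributylstannylmethyl ether of 13 | COc1ccc(CO[C@H](C(OC[Sn](CCCC)(CCCC)CCCC)C(C)=C)C/C(CO[Si](c2ccccc2)(c2ccccc2)C(C)(C)C)=C/CO[Si](CC)(CC)CC)cc1 | intermediate
17 | lithiomethyl ether of 13 (not isolated) | COc1ccc(CO[C@H](C(OC[Li])C(C)=C)C/C(CO[Si](c2ccccc2)(c2ccccc2)C(C)(C)C)=C/CO[Si](CC)(CC)CC)cc1 | intermediate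
18 | (3Z,5S,7Z)-7-[(tert-butyldiphenylsilyloxy)methyl]-5-[(4-methoxybenzyl)oxy]-3-methyl-9-(triethylsilyloxy)nona-3,7-dien-1-ol | OCC/C(C)=C\[C@@H](OCc1ccc(OC)cc1)C/C(CO[Si](c2ccccc2)(c2ccccc2)C(C)(C)C)=C/CO[Si](CC)(CC)CC | intermediate
19 | tert-butyldimethylsilyl ether of 18 (silyl on the C8 oxygen) | CC(C)(C)[Si](C)(C)OCC/C(C)=C\[C@@H](OCc1ccc(OC)cc1)C/C(CO[Si](c2ccccc2)(c2ccccc2)C(C)(C)C)=C/CO[Si](CC)(CC)CC | intermediate
20 | (2Z,5S,6Z)-9-(tert-butyldimethylsilyloxy)-3-[(tert-butyldiphenylsilyloxy)methyl]-5-[(4-methoxybenzyl)oxy]-7-methylnona-2,6-dien-1-ol | CC(C)(C)[Si](C)(C)OCC/C(C)=C\[C@@H](OCc1ccc(OC)cc1)C/C(CO[Si](c2ccccc2)(c2ccccc2)C(C)(C)C)=C/CO | intermediate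
21 | (2Z,5S,6Z)-9-(tert-butyldimethylsilyloxy)-3-[(tert-butyldiphenylsilyloxy)methyl]-5-[(4-methoxybenzyl)oxy]-7-methylnona-2,6-dienal | CC(C)(C)[Si](C)(C)OCC/C(C)=C\[C@@H](OCc1ccc(OC)cc1)C/C(CO[Si](c2ccccc2)(c2ccccc2)C(C)(C)C)=C/C=O | intermediate
22 | methyl propiolate | COC(=O)C#C | starting material
23 | methyl (4R,5Z,8S,9Z)-12-(tert-butyldimethylsilyloxy)-6-[(tert-butyldiphenylsilyloxy)methyl]-4-hydroxy-8-[(4-methoxybenzyl)oxy]-10-methyldodeca-5,9-dien-2-ynoate | COC(=O)C#C[C@H](O)/C=C(\CO[Si](c1ccccc1)(c1ccccc1)C(C)(C)C)C[C@H](OCc1ccc(OC)cc1)/C=C(/C)CCO[Si](C)(C)C(C)(C)C | intermediate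
24 | (2Z)-alkene from semihydrogenation of 23: methyl Z-γ-hydroxy enoate (not isolated) | COC(=O)/C=C\[C@H](O)/C=C(\CO[Si](c1ccccc1)(c1ccccc1)C(C)(C)C)C[C@H](OCc1ccc(OC)cc1)/C=C(/C)CCO[Si](C)(C)C(C)(C)C | intermediate
25 | (5S)-5-{(1Z,4S,5Z)-8-(tert-butyldimethylsilyloxy)-2-[(tert-butyldiphenylsilyloxy)methyl]-4-[(4-methoxybenzyl)oxy]-6-methylocta-1,5-dien-1-yl}furan-2(5H)-one | O=C1C=C[C@@H](/C=C(\CO[Si](c2ccccc2)(c2ccccc2)C(C)(C)C)C[C@H](OCc2ccc(OC)cc2)/C=C(/C)CCO[Si](C)(C)C(C)(C)C)O1 | intermediate
26 | (5S)-5-{(1Z,4S,5Z)-2-[(tert-butyldiphenylsilyloxy)methyl]-8-hydroxy-4-[(4-methoxybenzyl)oxy]-6-methylocta-1,5-dien-1-yl}furan-2(5H)-one | O=C1C=C[C@@H](/C=C(\CO[Si](c2ccccc2)(c2ccccc2)C(C)(C)C)C[C@H](OCc2ccc(OC)cc2)/C=C(/C)CCO)O1 | intermediate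
27 | (3Z,5S,7Z)-7-[(tert-butyldiphenylsilyloxy)methyl]-5-[(4-methoxybenzyl)oxy]-3-methyl-8-[(2S)-5-oxo-2,5-dihydrofuran-2-yl]octa-3,7-dienal | O=C1C=C[C@@H](/C=C(\CO[Si](c2ccccc2)(c2ccccc2)C(C)(C)C)C[C@H](OCc2ccc(OC)cc2)/C=C(/C)CC=O)O1 | intermediate
28 | bis(diiodosamarium) C8-alkoxide C12-enolate of 29 (not isolated) | C1[C@@H](O[Sm](I)I)[C@H]2C=C(O[Sm](I)I)O[C@@H]2/C=C(\CO[Si](c3ccccc3)(c3ccccc3)C(C)(C)C)C[C@H](OCc3ccc(OC)cc3)/C=C1/C | intermediate
29 | (2S,6R,7R,8R)-15-(tert-butyldiphenylsilyloxy)-8-hydroxy-2-[(4-methoxybenzyl)oxy]germacra-1(10),4-dien-12,6-olide (C1=C10 cis in the ring, C4=C5 trans in the ring, lactone trans-fused) | C1[C@@H](O)[C@H]2CC(=O)O[C@@H]2/C=C(\CO[Si](c3ccccc3)(c3ccccc3)C(C)(C)C)C[C@H](OCc3ccc(OC)cc3)/C=C1/C | intermediate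
30 | 8-O-tert-butyldimethylsilyl ether of 29 | C1[C@@H](O[Si](C)(C)C(C)(C)C)[C@H]2CC(=O)O[C@@H]2/C=C(\CO[Si](c3ccccc3)(c3ccccc3)C(C)(C)C)C[C@H](OCc3ccc(OC)cc3)/C=C1/C | intermediate
31 | N,N-dimethylmethyleneiminium iodide (Eschenmoser's salt) | C=[N+](C)C.[I-] | starting material
32 | lithium enolate of 30 (C11=C12–OLi; not isolated) | C1[C@@H](O[Si](C)(C)C(C)(C)C)[C@H]2C=C(O[Li])O[C@@H]2/C=C(\CO[Si](c3ccccc3)(c3ccccc3)C(C)(C)C)C[C@H](OCc3ccc(OC)cc3)/C=C1/C | intermediate
33 | 11-(dimethylaminomethyl) derivative of 30 (C11 epimers) | C1[C@@H](O[Si](C)(C)C(C)(C)C)[C@H]2C(CN(C)C)C(=O)O[C@@H]2/C=C(\CO[Si](c3ccccc3)(c3ccccc3)C(C)(C)C)C[C@H](OCc3ccc(OC)cc3)/C=C1/C | intermediate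
34 | 11-(trimethylammoniomethyl) derivative of 30, iodide (not isolated) | C1[C@@H](O[Si](C)(C)C(C)(C)C)[C@H]2C(C[N+](C)(C)C)C(=O)O[C@@H]2/C=C(\CO[Si](c3ccccc3)(c3ccccc3)C(C)(C)C)C[C@H](OCc3ccc(OC)cc3)/C=C1/C.[I-] | intermediate
35 | 8-(tert-butyldimethylsilyloxy)-15-(tert-butyldiphenylsilyloxy)-2-[(4-methoxybenzyl)oxy]germacra-1(10),4,11(13)-trien-12,6-olide (stereocentres as in 30) | C=C1C(=O)O[C@@H]2/C=C(\CO[Si](c3ccccc3)(c3ccccc3)C(C)(C)C)C[C@H](OCc3ccc(OC)cc3)/C=C(/C)C[C@@H](O[Si](C)(C)C(C)(C)C)[C@@H]12 | intermediate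
36 | C2 alcohol: 35 with OH in place of OPMB | C=C1C(=O)O[C@@H]2/C=C(\CO[Si](c3ccccc3)(c3ccccc3)C(C)(C)C)C[C@H](O)/C=C(/C)C[C@@H](O[Si](C)(C)C(C)(C)C)[C@@H]12 | intermediate
37 | tigloyl chloride, (E)-2-methylbut-2-enoyl chloride | C/C=C(\C)C(=O)Cl | starting material
38 | 2-O-tigloyl derivative of 36 | C=C1C(=O)O[C@@H]2/C=C(\CO[Si](c3ccccc3)(c3ccccc3)C(C)(C)C)C[C@H](OC(=O)/C(C)=C/C)/C=C(/C)C[C@@H](O[Si](C)(C)C(C)(C)C)[C@@H]12 | intermediate
39 | (2S,6R,7R,8R)-8,15-dihydroxy-2-(tigloyloxy)germacra-1(10),4,11(13)-trien-12,6-olide | C=C1C(=O)O[C@@H]2/C=C(\CO)C[C@H](OC(=O)/C(C)=C/C)/C=C(/C)C[C@@H](O)[C@@H]12 | intermediate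
40 | (2S,6R,7R,8R)-15-acetoxy-8-hydroxy-2-(tigloyloxy)germacra-1(10),4,11(13)-trien-12,6-olide (CNP0129394.2) | C=C1C(=O)O[C@@H]2/C=C(\COC(C)=O)C[C@H](OC(=O)/C(C)=C/C)/C=C(/C)C[C@@H](O)[C@@H]12 | target

Total step count: 26. Longest linear sequence: 25 steps (1 to 40 through steps 1–3 and 5–26); step 4 is the only side branch.

Steps most likely to fail

Step 19 (the proposed new method). The ten-membered radical closure is slow, so intermolecular pinacol coupling or simple reduction of the aldehyde may outrun it. Electron transfer to the butenolide, with loss of the C6 carboxylate, is a second failure path, and the chelate may not control the C8 face.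

Step 15. Facial discrimination by the zinc catalyst may be insufficient on this Z-configured, β,β-disubstituted enal, and the Lewis-acidic zinc may isomerise the enal to the E form. The fallback sets out from 21 and comes back at 23. Addition of lithiated methyl propiolate (LiN(SiMe3)2, THF, −78 °C) would give the C6-epimeric alcohols F1, and Dess–Martin oxidation the ynone F2. Corey–Bakshi–Shibata reduction ((R)-2-methyl-CBS-oxazaborolidine, catecholborane, −78 °C, alkynyl as the small group) would set C6 by reagent control in a ketone reduction and give 23.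

Step 2. Discrimination between the two primary hydroxyls may be poor, giving bis-silylation and silylation at C15–OH. The fallback sets out from 1 and comes back at 3. Monosilylation of 1 with a deficit of TESCl (imidazole, excess diol) would give 4-(triethylsilyloxy)but-2-yn-1-ol F3. Palladium-catalysed hydrostannation (Bu3SnH, PdCl2(PPh3)2) should then place tin on the alkyne carbon next to the free hydroxymethyl group and away from the bulky silyloxymethyl group, giving 3 with the regiochemistry fixed by the order of events.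

Further compounds
F1 | step 15 | C4-epimeric mixture of 23 (both configurations at C6 of the target numbering) | COC(=O)C#CC(O)/C=C(\CO[Si](c1ccccc1)(c1ccccc1)C(C)(C)C)C[C@H](OCc1ccc(OC)cc1)/C=C(/C)CCO[Si](C)(C)C(C)(C)C
F2 | step 15 | methyl (5Z,8S,9Z)-12-(tert-butyldimethylsilyloxy)-6-[(tert-butyldiphenylsilyloxy)methyl]-8-[(4-methoxybenzyl)oxy]-10-methyl-4-oxododeca-5,9-dien-2-ynoate | COC(=O)C#CC(=O)/C=C(\CO[Si](c1ccccc1)(c1ccccc1)C(C)(C)C)C[C@H](OCc1ccc(OC)cc1)/C=C(/C)CCO[Si](C)(C)C(C)(C)C
F3 | step 2 | 4-(triethylsilyloxy)but-2-yn-1-ol | CC[Si](CC)(CC)OCC#CCO
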